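The route rests on cutting two neighbouring bonds of the γ-lactone ring (O1, C2, C3, C4, C5): the O1–C5 bond and the bond from C4 to its carboxyl carbon. Because O1 and that carboxyl are on the adjacent ring carbons C5 and C4, both can be delivered across a (Z)-C4=C5 alkene whose chain already ends in the C2 carboxyl. One palladium-catalysed oxypalladation–carbonylation should close the ring, attach the C4 ester and set both stereocentres, with alkene geometry giving the cis relation and a chiral ligand the absolute sense. The precursor is a linear (Z)-alk-3-enoic acid carrying the ketone as a dioxolane; the C3 methylene follows last.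

Key step: step 6

Assumption: the alkoxy group of the C4 ester is a spectator, so the carbonylation is run with benzyl alcohol (a benzyl ester falls to neutral hydrogenolysis, whereas hydroxide on a methyl ester would endanger the cis centre at C4 and an acidic relactonisation the dioxolane); the enantiomer of the ligand that gives the (2S,3S) series is used in step 6; ring atoms are numbered O1, C2 (lactone carbonyl), C3, C4 (carboxyl-bearing), C5 (chain-bearing) in the text, while systematic names count the ring from the other side.

Step 1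
Reactants: 1 15-pentadecanolide (oxacyclohexadecan-2-one)
Product: 2 15-hydroxy-N-methoxy-N-methylpentadecanamide
Conditions: MeNH(OMe)·HCl (2 equiv), i-PrMgCl (4 equiv), THF, −20 to 0 °C; aq. NH4Cl
Reagents that add atoms: N,O-dimethylhydroxylamine hydrochloride, CNOC.Cl
Why: Weinreb amide formation: the chloromagnesium amide made from the amine salt and i-PrMgCl should open the unstrained macrolactone as it would an ester, and the resulting N-methoxy-N-methylamide does not react further at this temperature.

Step 2
Reactants: 2 15-hydroxy-N-methoxy-N-methylpentadecanamide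
Product: 3 16-hydroxyhexadecan-2-one
Conditions: MeMgBr (3 equiv), THF, 0 °C to rt; aq. NH4Cl
Reagents that add atoms: methylmagnesium bromide, C[Mg]Br
Why: Weinreb ketone synthesis: one equivalent of MeMgBr is spent on the free hydroxyl and the magnesium chelate of the adduct holds the carbonyl at the ketone level until aqueous work-up, so no tertiary alcohol should form.

Step 3
Reactants: 3 16-hydroxyhexadecan-2-one
Product: 4 14-(2-methyl-1,3-dioxolan-2-yl)tetradecan-1-ol
Conditions: HOCH2CH2OH (5 equiv), p-TsOH·H2O (cat.), benzene, reflux, Dean–Stark; Et3N quench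
Reagents that add atoms: ethylene glycol, OCCO
Why: Acid-catalysed ketalisation with azeotropic removal of water: the cyclic dioxolane from the excess diol is favoured over mixed ketals with the remote primary hydroxyl, which stays free.

Step 4
Reactants: 4 14-(2-methyl-1,3-dioxolan-2-yl)tetradecan-1-ol
Product: 5 14-(2-methyl-1,3-dioxolan-2-yl)tetradecanal
Conditions: TEMPO (10 mol%), PhI(OAc)2 (1.1 equiv), dry CH2Cl2, rt; aq. NaHCO3/Na2S2O3 wash
Reagents that add atoms: none
Why: Oxoammonium (TEMPO) oxidation of the primary alcohol stops at the aldehyde in the absence of water and releases only acetic acid, to which the dioxolane is inert under anhydrous conditions.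

Step 5
Reactants: 5 14-(2-methyl-1,3-dioxolan-2-yl)tetradecanal; 6 (2-carboxyethyl)triphenylphosphonium bromide
Product: 8 (3Z)-17-(2-methyl-1,3-dioxolan-2-yl)heptadec-3-enoic acid, via ylide carboxylate 7 (not isolated)
Conditions: 6 (1.3 equiv), NaN(SiMe3)2 (2.6 equiv), THF, −78 to 0 °C; then 5, −78 °C to rt; cold 10% aq. citric acid to pH 4–5, fast extraction
Reagents that add atoms: none
Why: Wittig reaction of a salt-free non-stabilised ylide: the sodium base gives the ylide carboxylate, whose kinetically formed cis-oxaphosphetane should collapse to the (Z)-alkene, and the double bond stays β,γ because the carboxyl is already deprotonated.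

Step 6
Reactants: 8 (3Z)-17-(2-methyl-1,3-dioxolan-2-yl)heptadec-3-enoic acid; 9 carbon monoxide; 10 benzyl alcohol
Product: 11 benzyl (2S,3S)-2-[13-(2-methyl-1,3-dioxolan-2-yl)tridecyl]-5-oxooxolane-3-carboxylate
Conditions: Pd(OCOCF3)2 (10 mol%), Ph-box [2,2′-(propane-2,2-diyl)bis(4-phenyl-4,5-dihydro-1,3-oxazole)] (12 mol%, whichever enantiomer leads to (2S,3S)-11), p-benzoquinone (2 equiv), CO (1 atm), BnOH (5 equiv), 4 Å MS, CH2Cl2, 0 °C to rt
Reagents that add atoms: none
Why: Proposed new method: divalent palladium held by the bis(oxazoline) coordinates the C4=C5 alkene of 8, the free C2 carboxyl attacks C5 on the face away from the metal (anti-oxypalladation, O1–C5 bond), CO inserts into the C4–palladium bond with retention, benzyl alcohol cleaves the acyl–palladium to the C4 ester, and p-benzoquinone returns zerovalent palladium to the divalent state. The closest known reactions are the palladium-catalysed oxidative cyclisation–alkoxycarbonylation of alkenols, which has been rendered asymmetric with bis(oxazoline) ligands, and the oxidative 5-endo lactonisation of alk-3-enoic acids to butenolides. The lactone ring closes in the 5-endo-trig mode. C5 is set by the chiral ligand, which must choose one face of the alkene, and C4 is set relative to C5 by the substrate, because anti addition across the (Z)-alkene followed by retentive insertion puts the ester cis to the chain. The step needs CO insertion to beat β-hydride elimination and 5-endo to beat 4-exo attack: after anti addition the C5 hydrogen is anti to palladium, only a C3 hydrogen is syn and the chelated, CO-saturated metal offers no free cis site, while attack at C4 would give a strained β-lactone.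

Step 7
Reactants: 11 benzyl (2S,3S)-2-[13-(2-methyl-1,3-dioxolan-2-yl)tridecyl]-5-oxooxolane-3-carboxylate
Product: 12 (2S,3S)-2-[13-(2-methyl-1,3-dioxolan-2-yl)tridecyl]-5-oxooxolane-3-carboxylic acid
Conditions: H2 (1 atm), 10% Pd/C, EtOAc, rt
Reagents that add atoms: none
Why: Hydrogenolysis of the benzyl ester over Pd/C runs under neutral conditions, so the C4 centre α to the ester keeps its configuration and the lactone and dioxolane are not touched.

Step 8
Reactants: 12 (2S,3S)-2-[13-(2-methyl-1,3-dioxolan-2-yl)tridecyl]-5-oxooxolane-3-carboxylic acid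
Product: 14 (2S,3S)-4-methylidene-2-[13-(2-methyl-1,3-dioxolan-2-yl)tridecyl]-5-oxooxolane-3-carboxylic acid, via malonic diacid 13 (not isolated)
Conditions: CH3OMgOCO2CH3 (2 M in DMF, 30–40 equiv), 130 °C, N2; ice-cold 1 M HCl/EtOAc, fast extraction; then 37% aq. HCHO, PhNHMe, NaOAc, AcOH, rt
Reagents that add atoms: formaldehyde, C=O (the methylidene carbon of 14); methyl magnesium carbonate, COC(=O)O[Mg]OC (the extra carboxyl of 13, lost again as CO2)
Why: Carboxylation of the lactone α-carbon C3 with CH3OMgOCO2CH3 (driven by the magnesium chelate of the malonate) followed by decarboxylative Mannich methylenation is the established α-methylenation of paraconic acids; C4 is α to a carboxylate, is not deprotonated and should stay cis to the chain, and any ketal lost in the acidic work-ups only anticipates step 9.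

Step 9
Reactants: 14 (2S,3S)-4-methylidene-2-[13-(2-methyl-1,3-dioxolan-2-yl)tridecyl]-5-oxooxolane-3-carboxylic acid
Product: 15 allo-pertusaric acid, (2S,3S)-4-methylidene-5-oxo-2-(14-oxopentadecyl)oxolane-3-carboxylic acid
Conditions: 1 M aq. HCl, THF, rt
Reagents that add atoms: water, O
Why: Acid-catalysed hydrolysis of the dioxolane frees the methyl ketone under conditions to which the α-methylene lactone and the carboxylic acid are stable, and no stereocentre should epimerise in dilute acid at room temperature.

Compound list

1 | 15-pentadecanolide (oxacyclohexadecan-2-one) | O=C1CCCCCCCCCCCCCCO1 | starting material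
2 | 15-hydroxy-N-methoxy-N-methylpentadecanamide | CON(C)C(=O)CCCCCCCCCCCCCCO | intermediate
3 | 16-hydroxyhexadecan-2-one | CC(=O)CCCCCCCCCCCCCCO | intermediate
4 | 14-(2-methyl-1,3-dioxolan-2-yl)tetradecan-1-ol | CC1(CCCCCCCCCCCCCCO)OCCO1 | intermediate
5 | 14-(2-methyl-1,3-dioxolan-2-yl)tetradecanal | CC1(CCCCCCCCCCCCCC=O)OCCO1 | intermediate
6 | (2-carboxyethyl)triphenylphosphonium bromide | OC(=O)CC[P+](c1ccccc1)(c2ccccc2)c3ccccc3.[Br-] | starting material
7 | sodium 3-(triphenyl-λ5-phosphanylidene)propanoate (ylide carboxylate) | [Na+].[O-]C(=O)CC=P(c1ccccc1)(c2ccccc2)c3ccccc3 | intermediate (not isolated)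
8 | (3Z)-17-(2-methyl-1,3-dioxolan-2-yl)heptadec-3-enoic acid | OC(=O)C/C=C\CCCCCCCCCCCCCC1(C)OCCO1 | intermediate
9 | carbon monoxide | [C-]#[O+] | starting material
10 | benzyl alcohol | OCc1ccccc1 | starting material
11 | benzyl (2S,3S)-2-[13-(2-methyl-1,3-dioxolan-2-yl)tridecyl]-5-oxooxolane-3-carboxylate (cis) | C1C(=O)O[C@@H](CCCCCCCCCCCCCC2(C)OCCO2)[C@H]1C(=O)OCc3ccccc3 | intermediate
12 | (2S,3S)-2-[13-(2-methyl-1,3-dioxolan-2-yl)tridecyl]-5-oxooxolane-3-carboxylic acid (cis) | C1C(=O)O[C@@H](CCCCCCCCCCCCCC2(C)OCCO2)[C@H]1C(=O)O | intermediate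
13 | (2S,3S)-2-[13-(2-methyl-1,3-dioxolan-2-yl)tridecyl]-5-oxooxolane-3,4-dicarboxylic acid (mixture of epimers at the new malonic carbon) | OC(=O)C1C(=O)O[C@@H](CCCCCCCCCCCCCC2(C)OCCO2)[C@H]1C(=O)O | intermediate (not isolated)
14 | (2S,3S)-4-methylidene-2-[13-(2-methyl-1,3-dioxolan-2-yl)tridecyl]-5-oxooxolane-3-carboxylic acid | C=C1C(=O)O[C@@H](CCCCCCCCCCCCCC2(C)OCCO2)[C@H]1C(=O)O | intermediate
15 | allo-pertusaric acid, (2S,3S)-4-methylidene-5-oxo-2-(14-oxopentadecyl)oxolane-3-carboxylic acid | C=C1C(=O)O[C@@H](CCCCCCCCCCCCCC(C)=O)[C@H]1C(=O)O | target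

Total step count: 9. Longest linear sequence: 9 steps (1 to 15); 6, 9 and 10 enter as purchased materials.

Steps most likely to fail

Step 6 (Proposed new method). The ligand may discriminate the two alkene faces poorly. β-Hydride elimination towards C3 may outrun CO insertion and drain material into the butenolide. Delivery of the carboxylate from the metal (syn addition) may erode the cis relation. Acid released from the palladium salt may open the dioxolane. The fallback uses known chemistry, sets out from 5 and comes back at 11, with both centres set by auxiliary and substrate control. Aldehyde 5 would undergo an acetate aldol addition with the divalent tin enolate of (4S)-3-acetyl-4-(propan-2-yl)-1,3-thiazolidine-2-thione (Sn(OSO2CF3)2, N-ethylpiperidine, CH2Cl2, −78 °C). The (4S)-auxiliary is expected from the chelated chair model to give the 3S carbinol, and the (4R)-auxiliary would be taken if the sense proves opposite. The product, separable from its diastereomer on silica, is (3S)-3-hydroxy-16-(2-methyl-1,3-dioxolan-2-yl)-1-[(4S)-4-(propan-2-yl)-2-sulfanylidene-1,3-thiazolidin-3-yl]hexadecan-1-one F1. Benzyl alcohol with DMAP in CH2Cl2 would displace the auxiliary to give benzyl (3S)-3-hydroxy-16-(2-methyl-1,3-dioxolan-2-yl)hexadecanoate F2. Fráter–Seebach alkylation of its dianion (LiN(i-Pr)2, 2.2 equiv, THF, −78 to −20 °C; allyl bromide, DMPU) should give the anti product benzyl (2S,3S)-3-hydroxy-16-(2-methyl-1,3-dioxolan-2-yl)-2-(prop-2-en-1-yl)hexadecanoate F3. Its anti relation becomes the cis relation of the lactone. Ozonolysis (O3, CH2Cl2, −78 °C; PPh3) would give the lactol benzyl (2S,3S)-5-hydroxy-2-[13-(2-methyl-1,3-dioxolan-2-yl)tridecyl]oxolane-3-carboxylate F4. Oxidation of the lactol with TEMPO/PhI(OAc)2 in CH2Cl2 returns to 11.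

Step 8. At 130 °C the C4 centre may epimerise to the trans series. The ketal may be lost before carboxylation is complete, in which case the methyl ketone would be carboxylated and methylenated as well. The fallback sets out from 12 and comes back at 14, and brings in the methylene carbon as an iminium electrophile at low temperature. The dianion of 12 (LiN(SiMe3)2, 2.2 equiv, THF, −78 °C; carboxylate plus C3 lactone enolate) would be trapped with Eschenmoser's salt (CH2=NMe2+ I−). This gives (2S,3S)-4-[(dimethylamino)methyl]-2-[13-(2-methyl-1,3-dioxolan-2-yl)tridecyl]-5-oxooxolane-3-carboxylic acid F5. Quaternisation with MeI in MeOH followed by aq. NaHCO3/CH2Cl2 eliminates the amine and returns to 14.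

Step 5. The (Z)-selectivity may be incomplete, and any (E)-alkene would be carried into trans lactone by the anti addition of step 6. The double bond may also migrate into conjugation, and the ketal may be lost on acidification. The fallback sets out from 5 and comes back at 8, and fixes the geometry by semi-hydrogenation. Seyferth–Gilbert homologation of 5 with dimethyl (1-diazo-2-oxopropyl)phosphonate (K2CO3, MeOH, rt) would give 2-methyl-2-(pentadec-14-yn-1-yl)-1,3-dioxolane F6. Its lithium acetylide (n-BuLi, THF, −78 °C) would open ethylene oxide in the presence of BF3·OEt2 at −78 °C to give 17-(2-methyl-1,3-dioxolan-2-yl)heptadec-3-yn-1-ol F7. TEMPO/PhI(OAc)2 in MeCN/H2O would oxidise it to 17-(2-methyl-1,3-dioxolan-2-yl)heptadec-3-ynoic acid F8. Hydrogenation over Pd/CaCO3 poisoned with Pb(OAc)2, with quinoline in EtOAc, returns to 8.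

Further compounds

F1 | step 6 | (3S)-3-hydroxy-16-(2-methyl-1,3-dioxolan-2-yl)-1-[(4S)-4-(propan-2-yl)-2-sulfanylidene-1,3-thiazolidin-3-yl]hexadecan-1-one | O[C@@H](CCCCCCCCCCCCCC1(C)OCCO1)CC(=O)N2[C@@H](C(C)C)CSC2=S
F2 | step 6 | benzyl (3S)-3-hydroxy-16-(2-methyl-1,3-dioxolan-2-yl)hexadecanoate | O[C@@H](CCCCCCCCCCCCCC1(C)OCCO1)CC(=O)OCc2ccccc2
F3 | step 6 | benzyl (2S,3S)-3-hydroxy-16-(2-methyl-1,3-dioxolan-2-yl)-2-(prop-2-en-1-yl)hexadecanoate | O[C@@H](CCCCCCCCCCCCCC1(C)OCCO1)[C@H](CC=C)C(=O)OCc2ccccc2
F4 | step 6 | benzyl (2S,3S)-5-hydroxy-2-[13-(2-methyl-1,3-dioxolan-2-yl)tridecyl]oxolane-3-carboxylate (lactol, both anomers) | C1C(O)O[C@@H](CCCCCCCCCCCCCC2(C)OCCO2)[C@H]1C(=O)OCc3ccccc3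
F5 | step 8 | (2S,3S)-4-[(dimethylamino)methyl]-2-[13-(2-methyl-1,3-dioxolan-2-yl)tridecyl]-5-oxooxolane-3-carboxylic acid | CN(C)CC1C(=O)O[C@@H](CCCCCCCCCCCCCC2(C)OCCO2)[C@H]1C(=O)O
F6 | step 5 | 2-methyl-2-(pentadec-14-yn-1-yl)-1,3-dioxolane | C#CCCCCCCCCCCCCCC1(C)OCCO1
F7 | step 5 | 17-(2-methyl-1,3-dioxolan-2-yl)heptadec-3-yn-1-ol | OCCC#CCCCCCCCCCCCCCC1(C)OCCO1
F8 | step 5 | 17-(2-methyl-1,3-dioxolan-2-yl)heptadec-3-ynoic acid | OC(=O)CC#CCCCCCCCCCCCCCC1(C)OCCO1
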